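## Structural features

The target is a 1,1-diaryl-6-methylheptane. One sp3 methine carries a 5-methylhexyl chain and two 5,7-dihydroxy-2,2-dimethylchroman-6-yl groups. Ring A bears an (R)-2-methylbutanoyl group at C8 and ring B an isobutyryl group at C8, so the two aryl groups differ by a single methylene far from the methine, and every carbon of both benzene rings is substituted. There are two stereocentres, the ketone α-carbon of ring A and the methine (R by the sequence rule, ring A ranking above ring B); they lie five bonds apart, are not adjacent and cannot steer each other. The fragile points are the enolisable α-carbon of the aryl ketone, the oxidation-prone phloroglucinol nuclei, and the doubly benzylic methine flanked by ortho-hydroxyls, which strong acid can ionise and oxidants can turn into a quinone methide. The real difficulty is the methine: a congested carbon between two hexasubstituted arenes that are nearly identical, so a reagent would have to tell ethyl from methyl at long range unless the two rings are made different while the bond forms. A quieter problem is regiochemistry in each chroman, where the acyl group must sit at C8 next to O1 and not at C6. The key step uses the bond from the methine to C6 of ring B, which lies beside O5. Chain C2 and C3 together with O5 read as an ester, so O5–C3(=O)–C2–C1–C6–C5 is a latent six-membered lactone, a 4-aryl-3,4-dihydrocoumarin that a chiral carbene can build from an ynal and a phenol.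

## Logic of the disconnections

**23 to 22.** No skeletal bond is cut: the two O–benzyl bonds on ring A are put back and the chain is given a C3=C4 double bond. One hydrogenation then releases the tetraphenol and saturates the chain at the very end, so the oxidation-prone compound is handled only once. The forward step must spare two aryl ketones and the benzylic methine.

**22 to 19 and 20 (through 21).** The C3=C4 bond is cut by an olefination. This places a carbonyl at C3, which is exactly the carbon a lactone can supply, and the remaining five carbons come from a catalogue salt. The forward step has to run on a hemiacetal with acidic phenols and two enolisable ketones; alkene geometry does not matter.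

**19 to 18.** No bond is cut; C3 is raised to the ester level. The gain is that 18 is the direct product of an annulation. The demand is a partial reduction that takes the aryl ester before two hindered ketones.

**18 to 17 and 7.** The methine–C6 (ring B) bond and the O5–C(=O) bond are cut. This is the one bond at the stereocentre whose formation can be tied to ring closure, which turns a nearly symmetric diarylmethine into a face-selection problem on a planar acyl azolium. The two halves are chroman ketones of equal size. The forward step needs catalyst control of the β-face, tolerance of congestion, capped oxygens on ring A and free hydroxyls on ring B.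

**17 to 16, then to 14 and 15.** The C6 (ring A)–C(sp) bond is cut. An aryl–alkynyl bond is a standard coupling bond and the three-carbon unit is bought. The coupling must work on a di-ortho-alkoxy iodide, and the sensitive aldehyde is unmasked only after coupling.

**14 to 13 to 12.** The O7–benzyl and C6–I bonds are removed. Iodination is easiest and unambiguous on the free phenol, and the second benzyl ether must be in place before an alkyne arrives. The alkylation must not epimerise the ketone.

**12 to 11 and 5; 11 to 10; 10 to 1 and 8 (through 9).** The pyran bonds C4–C4a and O1–C2, the O–benzyl bond at the para oxygen, and the aryl–acyl bond are cut in turn. Benzylating the para oxygen before annulation leaves only ortho-hydroxyls free, so the ring oxygen must end next to the acyl group; without the block both the 6-acyl and the 8-acyl chroman could form. The gain is a symmetric triphenol and a chiral-pool acid. Acylation and all later steps must avoid enolisation toward the α-carbon.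

**7 to 6, then to 4 and 5; 4 to 3; 3 to 1 and 2.** The same cuts serve ring B. Here the blocking benzyl group is removed again, because the key step needs both O5 and O7 free.

## Other disconnections considered

**Alternative 1:** The cut is at the two aryl ether bonds O1–C8a, one in each pyran, so the precursor A2 is an open bis(aryl bromide) with two 3-hydroxy-3-methylbutyl arms. In the forward sense Pd(OAc)2, a bulky di-tert-butylbiarylphosphine and Cs2CO3 would close both rings by intramolecular C–O coupling to the tetra-benzyl ether A1.
- In its favour: both heterocycles form in one operation, and the bromide dictates where each ring oxygen goes. On that point it is better than the chosen plan, which needs a blocking group and an acid annulation. A1 is one hydrogenolysis from the target, which equals the last step of the chosen route.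
- Against it: reductive elimination of a tertiary alkoxide from divalent palladium is the most demanding class of C–O coupling. Each bromide sits between an acyl group and an alkyl arm, and the reaction must succeed twice in one molecule. Warm Cs2CO3 would also meet fully O-benzylated, unchelated ketones, exposing the α-stereocentre of ring A.
- Comparison: the step does not touch the methine. A2 must already hold the (R)-carbon between two hexasubstituted rings, so the central problem moves upstream into a precursor harder to make than 17 and 7. A metal-catalysed coupling replaces an organocatalytic cascade, and the long preparation of A2 would outweigh the short endgame.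

**Alternative 2:** The benzene ring of ring A is cut at C6–C7 and C4a–C5 (with C7–C8 re-formed). In the forward sense the pyran-fused cyclobutenone A4 is heated with the siloxyalkyne A5 in a Danheiser benzannulation (4π opening, [2+2], 4π opening, 6π closure) to give A3.
- In its favour: the cascade needs no reagent and is neutral. The polarised ynol ether fixes the substitution pattern, and O5 and O7 of ring A emerge differentiated as silyl ether and free phenol. The pyran oxygen is placed by construction. On regiocontrol of ring A and on mildness toward the methine it is better than the chosen plan.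
- Against it: A5 must carry the methine stereocentre beforehand as a propargylic carbon, which needs its own asymmetric step and must survive the strongly basic ynol ether formation. A3 still lacks both C8 acyl groups, so two different acylations would have to be steered onto two similar electron-rich rings of a molecule with an acid-labile doubly benzylic methine. A4 also needs a multistep preparation.
- Comparison: the stereochemical problem is moved, not solved. Four pericyclic events replace one catalytic cycle, and the count of steps after the key step would be clearly higher than the three of the chosen route.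

**Alternative 3:** The benzene ring of ring B is cut at C7–C8 and C5–C4a. In the forward sense the aryl-substituted bis(2,4,6-trichlorophenyl) malonate A7 is heated with the oxanylidene ketone A8, which is C-acylated at the enol ether α-carbon and then at the ring γ-carbon, to give A6.
- In its favour: ring B arrives with acyl group, pyran and both free hydroxyls in place, with no regiochemical question. A6 is one hydrogenolysis from the target, so the endgame is shorter than the chosen one (one step against three); on both points it is better.
- Against it: such double acylations need high temperature and release trichlorophenol. The malonate carries a very bulky secondary substituent. The γ-carbon of A8 becomes nucleophilic only through a dienol, so closure through the ketone oxygen to a pyranone competes. The ring A ketone α-carbon would be exposed to prolonged heat.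
- Comparison: the methine must be set earlier in A7, for example by an asymmetric conjugate addition to an alkylidene malonate, so an enantioselective β-functionalisation is needed in both plans. The chosen plan couples it to ring formation under mild catalysis, while this one adds a harsh thermal condensation afterwards. The overall step count would be similar or higher once A7 and A8 are made.

Key step: step 12

## Assumptions and remarks on the chemistry

- (R)-2-Methylbutanoic acid, (3-methylbutyl)triphenylphosphonium bromide and both antipodes of the aminoindanol-derived triazolium chloride are taken as catalogue compounds.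
- The structures of 17, 7 and 18 are consistent with the target atom by atom and no error was found in them; the methine is R in 18, 19, 22 and 23 because the ring A aryl group outranks the ring B aryl group (benzyl ethers against hydroxyls, and in 23 ethyl against methyl in the acyl group).
- Which antipode of the carbene gives the R methine cannot be derived safely by analogy; it is assumed that one trial with each antipode settles it.
- A free acylphloroglucinol can close the pyran on an ortho or on the para hydroxyl; the para oxygen is therefore benzylated before annulation in both series, at the cost of one step in ring A and two in ring B.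

## Route

Step 1
Reactants: 1 phloroglucinol; 2 isobutyryl chloride
Product: 3 2-methyl-1-(2,4,6-trihydroxyphenyl)propan-1-one
Conditions: AlCl3 (4 equiv), PhNO2–CH2Cl2, 0 °C → 40 °C; aq. HCl
Reagents that add atoms: none
Why: Friedel–Crafts C-acylation of a symmetric, very electron-rich arene; the first acyl group deactivates the ring as a chelated vinylogous acid, so monoacylation should prevail.

Step 2
Reactants: 3 2-methyl-1-(2,4,6-trihydroxyphenyl)propan-1-one
Product: 4 1-[4-(benzyloxy)-2,6-dihydroxyphenyl]-2-methylpropan-1-one
Conditions: BnOH (1.05 equiv), PPh3, DIAD, THF, 0 °C → rt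
Reagents that add atoms: benzyl alcohol, OCc1ccccc1
Why: Mitsunobu etherification; the para hydroxyl is the most acidic and the only one not hydrogen-bonded to the ketone, so it should be benzylated selectively and without C-alkylation. This benzyl group blocks the para oxygen for the annulation.

Step 3
Reactants: 4 1-[4-(benzyloxy)-2,6-dihydroxyphenyl]-2-methylpropan-1-one; 5 2-methylbut-3-en-2-ol
Product: 6 1-[5-(benzyloxy)-7-hydroxy-2,2-dimethylchroman-8-yl]-2-methylpropan-1-one
Conditions: 5 (1.2 equiv), BF3·OEt2 (1 equiv), dioxane, rt
Reagents that add atoms: none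
Why: Acid-catalysed prenylation–cyclisation (Friedel–Crafts alkylation by the dimethylallyl cation, then Markovnikov hydroalkoxylation); the two free ring carbons and the two free hydroxyls of 4 are symmetry-equivalent, so only the chroman with O1 next to the acyl group can form. A limited amount of 5 should hold back a second annulation.

Step 4
Reactants: 6 1-[5-(benzyloxy)-7-hydroxy-2,2-dimethylchroman-8-yl]-2-methylpropan-1-one
Product: 7 1-(5,7-dihydroxy-2,2-dimethylchroman-8-yl)-2-methylpropan-1-one (ring B phenol)
Conditions: H2 (1 atm), 10% Pd/C, EtOAc, rt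
Reagents that add atoms: none
Why: Hydrogenolysis of an aryl benzyl ether; the chelated, hindered aryl ketone should not be reduced at atmospheric pressure.

Step 5
Reactants: 8 (R)-2-methylbutanoic acid; 1 phloroglucinol
Product: 10 (2R)-2-methyl-1-(2,4,6-trihydroxyphenyl)butan-1-one, via (R)-2-methylbutanoyl chloride 9 (not isolated)
Conditions: (COCl)2, cat. DMF, CH2Cl2, 0 °C → rt; then 1, AlCl3 (4 equiv), PhNO2–CH2Cl2, 0 °C → rt; aq. HCl
Reagents that add atoms: none
Why: Base-free acid chloride formation (no ketene pathway) followed by Friedel–Crafts acylation at low temperature; the α-stereocentre comes from the chiral pool, and the product ketone, as an aluminium phenoxide chelate, has little tendency to enolise toward the α-carbon.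

Step 6
Reactants: 10 (2R)-2-methyl-1-(2,4,6-trihydroxyphenyl)butan-1-one
Product: 11 (2R)-1-[4-(benzyloxy)-2,6-dihydroxyphenyl]-2-methylbutan-1-one
Conditions: BnOH (1.05 equiv), PPh3, DIAD, THF, 0 °C → rt
Reagents that add atoms: benzyl alcohol, OCc1ccccc1
Why: Mitsunobu etherification of the most acidic, unchelated para hydroxyl under neutral conditions that leave the α-stereocentre alone; this benzyl group is both the regiochemical block and the later O5 protecting group of ring A.

Step 7
Reactants: 11 (2R)-1-[4-(benzyloxy)-2,6-dihydroxyphenyl]-2-methylbutan-1-one; 5 2-methylbut-3-en-2-ol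
Product: 12 (2R)-1-[5-(benzyloxy)-7-hydroxy-2,2-dimethylchroman-8-yl]-2-methylbutan-1-one
Conditions: 5 (1.2 equiv), BF3·OEt2 (1 equiv), dioxane, rt
Reagents that add atoms: none
Why: Same acid-catalysed prenylation–cyclisation as in step 3; only an ortho hydroxyl is free, so the acyl group ends at C8 beside O1, and the doubly chelated ketone should not enolise at room temperature.

Step 8
Reactants: 12 (2R)-1-[5-(benzyloxy)-7-hydroxy-2,2-dimethylchroman-8-yl]-2-methylbutan-1-one
Product: 13 (2R)-1-[5-(benzyloxy)-7-hydroxy-6-iodo-2,2-dimethylchroman-8-yl]-2-methylbutan-1-one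
Conditions: N-iodosuccinimide (1.05 equiv), MeCN, 0 °C → rt, dark
Reagents that add atoms: N-iodosuccinimide, O=C1CCC(=O)N1I
Why: Electrophilic aromatic iodination; C6 is the only ring CH and is activated by the ortho hydroxyl, the ortho benzyloxy group and the para ring oxygen.

Step 9
Reactants: 13 (2R)-1-[5-(benzyloxy)-7-hydroxy-6-iodo-2,2-dimethylchroman-8-yl]-2-methylbutan-1-one
Product: 14 (2R)-1-[5,7-bis(benzyloxy)-6-iodo-2,2-dimethylchroman-8-yl]-2-methylbutan-1-one
Conditions: BnBr (1.5 equiv), K2CO3 (2 equiv), DMF, rt → 40 °C
Reagents that add atoms: benzyl bromide, BrCc1ccccc1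
Why: Williamson ether synthesis on the chelated phenoxide; carbonate is too weak to enolise the twisted ketone at this temperature, and the ether must be in place before the alkyne arrives because an ortho-alkynyl phenol would cyclise to a benzofuran.

Step 10
Reactants: 14 (2R)-1-[5,7-bis(benzyloxy)-6-iodo-2,2-dimethylchroman-8-yl]-2-methylbutan-1-one; 15 prop-2-yn-1-ol
Product: 16 (2R)-1-[5,7-bis(benzyloxy)-6-(3-hydroxyprop-1-yn-1-yl)-2,2-dimethylchroman-8-yl]-2-methylbutan-1-one
Conditions: 15 (2 equiv), Pd(PPh3)2Cl2 (5 mol%), CuI (10 mol%), Et3N–THF, 60 °C, degassed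
Reagents that add atoms: none
Why: Sonogashira coupling; oxidative addition of the hindered, electron-rich aryl iodide to zerovalent palladium needs warming, after which the copper acetylide transmetalates and reductive elimination gives the aryl alkyne.

Step 11
Reactants: 16 (2R)-1-[5,7-bis(benzyloxy)-6-(3-hydroxyprop-1-yn-1-yl)-2,2-dimethylchroman-8-yl]-2-methylbutan-1-one
Product: 17 3-{5,7-bis(benzyloxy)-2,2-dimethyl-8-[(2R)-2-methylbutanoyl]chroman-6-yl}prop-2-ynal (ring A ynal)
Conditions: activated MnO2 (15 equiv), CH2Cl2, rt
Reagents that add atoms: none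
Why: MnO2 oxidation of an activated propargylic alcohol under neutral conditions, which stops at the aldehyde; the ynal should be used soon after filtration.

Step 12
Reactants: 17 3-{5,7-bis(benzyloxy)-2,2-dimethyl-8-[(2R)-2-methylbutanoyl]chroman-6-yl}prop-2-ynal; 7 1-(5,7-dihydroxy-2,2-dimethylchroman-8-yl)-2-methylpropan-1-one
Product: 18 (4R)-4-{5,7-bis(benzyloxy)-2,2-dimethyl-8-[(2R)-2-methylbutanoyl]chroman-6-yl}-5-hydroxy-8,8-dimethyl-6-(2-methylpropanoyl)-3,4,9,10-tetrahydro-2H,8H-pyrano[2,3-f]chromen-2-one
Conditions: 7 (1.2 equiv), (5aS,10bR)-2-mesityl-5a,10b-dihydro-4H,6H-indeno[2,1-b][1,2,4]triazolo[4,3-d][1,4]oxazin-2-ium chloride (15 mol%, antipode fixed by trial), toluene, 4 Å MS, 40 °C, no oxidant, no added base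
Reagents that add atoms: none
Why: The carbene adds to the aldehyde of 17, and the hydroxy-enamine so formed is protonated at the remote alkyne carbon and tautomerises, an internal redox that gives the (E)-α,β-unsaturated acyl azolium without an oxidant. Phenol 7 then bonds through C6 to the β-carbon, either by direct Michael addition or by O5 addition to the acyl carbon followed by a Claisen-type [3,3] shift, and the enol tautomerises to a saturated acyl azolium. O5 displaces the carbene in a 6-exo-trig acyl substitution that closes the lactone ring and frees the catalyst. The closest known reaction type is the carbene-catalysed redox annulation of ynals with naphthols, kojic acids and other enolisable phenols to dihydropyranones and dihydrocoumarins. The methine (4R) is set by the chiral carbene, whose indane wall shields one face of the planar acyl azolium; because ring B is tied into the lactone, the two faces differ strongly, whereas the two aryl groups of the target hardly differ. Site selectivity needs no control because C6 is the only unsubstituted carbon of 7; O5 should close in preference to the chelated O7, and a lactone through O7 would in any case converge after ring opening in step 14. Simple O-acylation is not a dead end, because the aryl ester of so acidic a phenol can be re-activated by the carbene. The benzyl ethers on ring A prevent cyclisation onto the alkyne, and the absence of base and oxidant spares the ketone α-stereocentre and the phloroglucinol ring.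

Step 13
Reactants: 18 (4R)-4-{5,7-bis(benzyloxy)-2,2-dimethyl-8-[(2R)-2-methylbutanoyl]chroman-6-yl}-5-hydroxy-8,8-dimethyl-6-(2-methylpropanoyl)-3,4,9,10-tetrahydro-2H,8H-pyrano[2,3-f]chromen-2-one
Product: 19 1-[(4R)-4-{5,7-bis(benzyloxy)-2,2-dimethyl-8-[(2R)-2-methylbutanoyl]chroman-6-yl}-2,5-dihydroxy-8,8-dimethyl-3,4,9,10-tetrahydro-2H,8H-pyrano[2,3-f]chromen-6-yl]-2-methylpropan-1-one (lactol, both C2 epimers)
Conditions: i-Bu2AlH (2.2 equiv), CH2Cl2, −78 °C; MeOH, then aq. KNaC4H4O6
Reagents that add atoms: none
Why: Partial reduction of an aryl ester lactone to the lactol, whose aluminium hemiacetal is stable at −78 °C. The first equivalent forms an aluminium phenoxide chelate that deactivates the ring B ketone, and the ring A ketone is di-ortho-substituted and α-branched, so the activated lactone should react first.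

Step 14
Reactants: 19 1-[(4R)-4-{5,7-bis(benzyloxy)-2,2-dimethyl-8-[(2R)-2-methylbutanoyl]chroman-6-yl}-2,5-dihydroxy-8,8-dimethyl-3,4,9,10-tetrahydro-2H,8H-pyrano[2,3-f]chromen-6-yl]-2-methylpropan-1-one; 20 (3-methylbutyl)triphenylphosphonium bromide
Product: 22 (2R)-1-{5,7-bis(benzyloxy)-6-[(1R,3Z)-1-[5,7-dihydroxy-2,2-dimethyl-8-(2-methylpropanoyl)chroman-6-yl]-6-methylhept-3-en-1-yl]-2,2-dimethylchroman-8-yl}-2-methylbutan-1-one, via (3-methylbutylidene)triphenylphosphorane 21 (not isolated)
Conditions: 20 (4.0 equiv), KN(SiMe3)2 (3.8 equiv), THF, 0 °C; then 19, −78 °C → 0 °C; aq. NH4Cl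
Reagents that add atoms: none
Why: Wittig olefination of the open hydroxy-aldehyde form of the lactol; the excess unstabilised ylide first deprotonates the acidic hydroxyls and then olefinates the aldehyde, mainly to the Z alkene, whose geometry is irrelevant. The hindered ketones should not react, and the low temperature limits enolisation of the ring A ketone.

Step 15
Reactants: 22 (2R)-1-{5,7-bis(benzyloxy)-6-[(1R,3Z)-1-[5,7-dihydroxy-2,2-dimethyl-8-(2-methylpropanoyl)chroman-6-yl]-6-methylhept-3-en-1-yl]-2,2-dimethylchroman-8-yl}-2-methylbutan-1-one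
Product: 23 (2R)-1-{6-[(1R)-1-[5,7-dihydroxy-2,2-dimethyl-8-(2-methylpropanoyl)chroman-6-yl]-6-methylheptyl]-5,7-dihydroxy-2,2-dimethylchroman-8-yl}-2-methylbutan-1-one (CNP0287681.1)
Conditions: H2 (1 atm), 10% Pd/C, EtOAc–EtOH, rt
Reagents that add atoms: none
Why: Heterogeneous hydrogenation saturates the alkene and hydrogenolyses both benzyl ethers in one operation; the neutral medium should leave both stereocentres and the chelated ketones untouched.

## Compound list

1 | phloroglucinol (benzene-1,3,5-triol) | Oc1cc(O)cc(O)c1 | starting material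
2 | isobutyryl chloride (2-methylpropanoyl chloride) | CC(C)C(=O)Cl | starting material
3 | 2-methyl-1-(2,4,6-trihydroxyphenyl)propan-1-one | CC(C)C(=O)c1c(O)cc(O)cc1O | intermediate
4 | 1-[4-(benzyloxy)-2,6-dihydroxyphenyl]-2-methylpropan-1-one | CC(C)C(=O)c1c(O)cc(OCc2ccccc2)cc1O | intermediate
5 | 2-methylbut-3-en-2-ol | CC(C)(O)C=C | starting material
6 | 1-[5-(benzyloxy)-7-hydroxy-2,2-dimethylchroman-8-yl]-2-methylpropan-1-one | CC(C)C(=O)c1c(O)cc(OCc3ccccc3)c2c1OC(C)(C)CC2 | intermediate
7 | 1-(5,7-dihydroxy-2,2-dimethylchroman-8-yl)-2-methylpropan-1-one (ring B phenol) | CC(C)C(=O)c1c(O)cc(O)c2c1OC(C)(C)CC2 | intermediate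
8 | (R)-2-methylbutanoic acid | CC[C@@H](C)C(=O)O | starting material
9 | (R)-2-methylbutanoyl chloride | CC[C@@H](C)C(=O)Cl | intermediate
10 | (2R)-2-methyl-1-(2,4,6-trihydroxyphenyl)butan-1-one | CC[C@@H](C)C(=O)c1c(O)cc(O)cc1O | intermediate
11 | (2R)-1-[4-(benzyloxy)-2,6-dihydroxyphenyl]-2-methylbutan-1-one | CC[C@@H](C)C(=O)c1c(O)cc(OCc2ccccc2)cc1O | intermediate
12 | (2R)-1-[5-(benzyloxy)-7-hydroxy-2,2-dimethylchroman-8-yl]-2-methylbutan-1-one | CC[C@@H](C)C(=O)c1c(O)cc(OCc3ccccc3)c2c1OC(C)(C)CC2 | intermediate
13 | (2R)-1-[5-(benzyloxy)-7-hydroxy-6-iodo-2,2-dimethylchroman-8-yl]-2-methylbutan-1-one | CC[C@@H](C)C(=O)c1c(O)c(I)c(OCc3ccccc3)c2c1OC(C)(C)CC2 | intermediate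
14 | (2R)-1-[5,7-bis(benzyloxy)-6-iodo-2,2-dimethylchroman-8-yl]-2-methylbutan-1-one | CC[C@@H](C)C(=O)c1c(OCc3ccccc3)c(I)c(OCc3ccccc3)c2c1OC(C)(C)CC2 | intermediate
15 | prop-2-yn-1-ol | OCC#C | starting material
16 | (2R)-1-[5,7-bis(benzyloxy)-6-(3-hydroxyprop-1-yn-1-yl)-2,2-dimethylchroman-8-yl]-2-methylbutan-1-one | CC[C@@H](C)C(=O)c1c(OCc3ccccc3)c(C#CCO)c(OCc3ccccc3)c2c1OC(C)(C)CC2 | intermediate
17 | 3-{5,7-bis(benzyloxy)-2,2-dimethyl-8-[(2R)-2-methylbutanoyl]chroman-6-yl}prop-2-ynal (ring A ynal) | CC[C@@H](C)C(=O)c1c(OCc3ccccc3)c(C#CC=O)c(OCc3ccccc3)c2c1OC(C)(C)CC2 | intermediate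
18 | (4R)-4-{5,7-bis(benzyloxy)-2,2-dimethyl-8-[(2R)-2-methylbutanoyl]chroman-6-yl}-5-hydroxy-8,8-dimethyl-6-(2-methylpropanoyl)-3,4,9,10-tetrahydro-2H,8H-pyrano[2,3-f]chromen-2-one | CC[C@@H](C)C(=O)c1c(OCc3ccccc3)c([C@H](CC(=O)O5)c6c5c7c(c(C(=O)C(C)C)c6O)OC(C)(C)CC7)c(OCc3ccccc3)c2c1OC(C)(C)CC2 | intermediate
19 | 1-[(4R)-4-{5,7-bis(benzyloxy)-2,2-dimethyl-8-[(2R)-2-methylbutanoyl]chroman-6-yl}-2,5-dihydroxy-8,8-dimethyl-3,4,9,10-tetrahydro-2H,8H-pyrano[2,3-f]chromen-6-yl]-2-methylpropan-1-one (lactol, both C2 epimers) | CC[C@@H](C)C(=O)c1c(OCc3ccccc3)c([C@H](CC(O)O5)c6c5c7c(c(C(=O)C(C)C)c6O)OC(C)(C)CC7)c(OCc3ccccc3)c2c1OC(C)(C)CC2 | intermediate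
20 | (3-methylbutyl)triphenylphosphonium bromide | CC(C)CC[P+](c1ccccc1)(c1ccccc1)c1ccccc1.[Br-] | starting material
21 | (3-methylbutylidene)triphenylphosphorane | CC(C)CC=P(c1ccccc1)(c1ccccc1)c1ccccc1 | intermediate
22 | (2R)-1-{5,7-bis(benzyloxy)-6-[(1R,3Z)-1-[5,7-dihydroxy-2,2-dimethyl-8-(2-methylpropanoyl)chroman-6-yl]-6-methylhept-3-en-1-yl]-2,2-dimethylchroman-8-yl}-2-methylbutan-1-one | CC[C@@H](C)C(=O)c1c(OCc3ccccc3)c([C@H](C/C=C\CC(C)C)c4c(O)c5c(c(C(=O)C(C)C)c4O)OC(C)(C)CC5)c(OCc3ccccc3)c2c1OC(C)(C)CC2 | intermediate
23 | (2R)-1-{6-[(1R)-1-[5,7-dihydroxy-2,2-dimethyl-8-(2-methylpropanoyl)chroman-6-yl]-6-methylheptyl]-5,7-dihydroxy-2,2-dimethylchroman-8-yl}-2-methylbutan-1-one (CNP0287681.1) | CC[C@@H](C)C(=O)c1c(O)c([C@H](CCCCC(C)C)c2c(O)c3c(c(C(=O)C(C)C)c2O)OC(C)(C)CC3)c(O)c2c1OC(C)(C)CC2 | target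

## Step count and least certain steps

Total step count: 15 (ring B series steps 1–4, ring A series steps 5–11, joint steps 12–15). Longest linear sequence: 11 steps (steps 5–15, from 1 and 8 to 23).

**Step 12 (key step).**
- What may go wrong: bond formation may stall, because each carbon to be joined is flanked by two ortho substituents; the phenol may drain into redox esterification; facial discrimination may be poor for an aryl-substituted acyl azolium.
- Fallback: it sets out from 14 and 7 and rejoins the route at 19, so it also passes over step 13. Suzuki–Miyaura coupling of 14 with the catalogue reagent (E)-2-(3,3-diethoxyprop-1-en-1-yl)-4,4,5,5-tetramethyl-1,3,2-dioxaborolane (Pd(OAc)2, 2-dicyclohexylphosphino-2',6'-dimethoxybiphenyl, K3PO4, toluene–water, 80 °C) should give the acetal (2R)-1-{5,7-bis(benzyloxy)-6-[(1E)-3,3-diethoxyprop-1-en-1-yl]-2,2-dimethylchroman-8-yl}-2-methylbutan-1-one F1. Dilute aqueous acid should then release the enal (2E)-3-{5,7-bis(benzyloxy)-2,2-dimethyl-8-[(2R)-2-methylbutanoyl]chroman-6-yl}prop-2-enal F2. An iminium-catalysed Friedel–Crafts alkylation of 7 with F2, using one antipode of 2-[diphenyl(trimethylsilyloxy)methyl]pyrrolidine with benzoic acid, is a known reaction type for naphthols and electron-rich phenols with enals and ends in hemiacetal closure, giving 19 directly. This changes the activation mode and the oxidation level but not the bond formed; it answers catalyst-specific failure better than it answers congestion.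

**Step 7 (and step 3, the same reaction).**
- What may go wrong: incomplete C-alkylation of the acyl-deactivated ring, a second annulation, or acid-induced cleavage or migration of the benzyl group.
- Fallback: it sets out from 11 and returns at 12. Condensation of 11 with 3-methylbut-2-enal and catalytic ethylenediammonium diacetate in refluxing toluene (Knoevenagel condensation, then oxa-6π electrocyclisation) should give the chromene (2R)-1-[5-(benzyloxy)-7-hydroxy-2,2-dimethyl-2H-chromen-8-yl]-2-methylbutan-1-one F3. Hydrogenation with H2 and RhCl(PPh3)3 should saturate the pyran double bond without touching the benzyl ether and give 12. In ring B the same condensation on 4 should give 1-[5-(benzyloxy)-7-hydroxy-2,2-dimethyl-2H-chromen-8-yl]-2-methylpropan-1-one F4, and H2 over Pd/C should then saturate and debenzylate it in one operation, returning at 7.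

**Step 13.**
- What may go wrong: competing hydride delivery to an aryl ketone, or collapse of the aluminium hemiacetal and over-reduction to the diol.
- Fallback: it sets out from 18 and returns at 19. Aminolysis with Me(MeO)NH·HCl and AlMe3 in CH2Cl2 should open only the lactone to the amide (3R)-3-{5,7-bis(benzyloxy)-2,2-dimethyl-8-[(2R)-2-methylbutanoyl]chroman-6-yl}-3-[5,7-dihydroxy-2,2-dimethyl-8-(2-methylpropanoyl)chroman-6-yl]-N-methoxy-N-methylpropanamide F5. Cp2Zr(H)Cl in THF at room temperature reduces such amides to aldehydes, and this bulky hydride should be shut out from both hindered ketones. The aldehyde closes to 19.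

**Step 14.**
- What may go wrong: epimerisation at the α-carbon of the ring A ketone by the basic ylide, or slow olefination of the poly-anionic hemiacetal.
- Fallback: it sets out from 19 and returns at 23. A Takai–Utimoto alkylidenation with 1,1-diiodo-3-methylbutane F6 (made from 3-methylbutanal hydrazone and iodine) and CrCl2 (divalent chromium) in THF–DMF is non-basic and aldehyde-selective. It should give the E alkene (2R)-1-{5,7-bis(benzyloxy)-6-[(1R,3E)-1-[5,7-dihydroxy-2,2-dimethyl-8-(2-methylpropanoyl)chroman-6-yl]-6-methylhept-3-en-1-yl]-2,2-dimethylchroman-8-yl}-2-methylbutan-1-one F7, which the conditions of step 15 convert into 23.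

## Further compounds

F1 | step 12 | (2R)-1-{5,7-bis(benzyloxy)-6-[(1E)-3,3-diethoxyprop-1-en-1-yl]-2,2-dimethylchroman-8-yl}-2-methylbutan-1-one | CC[C@@H](C)C(=O)c1c(OCc3ccccc3)c(/C=C/C(OCC)OCC)c(OCc3ccccc3)c2c1OC(C)(C)CC2
F2 | step 12 | (2E)-3-{5,7-bis(benzyloxy)-2,2-dimethyl-8-[(2R)-2-methylbutanoyl]chroman-6-yl}prop-2-enal | CC[C@@H](C)C(=O)c1c(OCc3ccccc3)c(/C=C/C=O)c(OCc3ccccc3)c2c1OC(C)(C)CC2
F3 | step 7 | (2R)-1-[5-(benzyloxy)-7-hydroxy-2,2-dimethyl-2H-chromen-8-yl]-2-methylbutan-1-one | CC[C@@H](C)C(=O)c1c(O)cc(OCc3ccccc3)c2c1OC(C)(C)C=C2
F4 | step 3 | 1-[5-(benzyloxy)-7-hydroxy-2,2-dimethyl-2H-chromen-8-yl]-2-methylpropan-1-one | CC(C)C(=O)c1c(O)cc(OCc3ccccc3)c2c1OC(C)(C)C=C2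
F5 | step 13 | (3R)-3-{5,7-bis(benzyloxy)-2,2-dimethyl-8-[(2R)-2-methylbutanoyl]chroman-6-yl}-3-[5,7-dihydroxy-2,2-dimethyl-8-(2-methylpropanoyl)chroman-6-yl]-N-methoxy-N-methylpropanamide | CC[C@@H](C)C(=O)c1c(OCc3ccccc3)c([C@H](CC(=O)N(C)OC)c4c(O)c5c(c(C(=O)C(C)C)c4O)OC(C)(C)CC5)c(OCc3ccccc3)c2c1OC(C)(C)CC2
F6 | step 14 | 1,1-diiodo-3-methylbutane | CC(C)CC(I)I
F7 | step 14 | (2R)-1-{5,7-bis(benzyloxy)-6-[(1R,3E)-1-[5,7-dihydroxy-2,2-dimethyl-8-(2-methylpropanoyl)chroman-6-yl]-6-methylhept-3-en-1-yl]-2,2-dimethylchroman-8-yl}-2-methylbutan-1-one | CC[C@@H](C)C(=O)c1c(OCc3ccccc3)c([C@H](C/C=C/CC(C)C)c4c(O)c5c(c(C(=O)C(C)C)c4O)OC(C)(C)CC5)c(OCc3ccccc3)c2c1OC(C)(C)CC2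
A1 | alternative 1 | (2R)-1-{5,7-bis(benzyloxy)-6-[(1R)-1-[5,7-bis(benzyloxy)-2,2-dimethyl-8-(2-methylpropanoyl)chroman-6-yl]-6-methylheptyl]-2,2-dimethylchroman-8-yl}-2-methylbutan-1-one (tetra-O-benzyl target) | CC[C@@H](C)C(=O)c1c(OCc3ccccc3)c([C@H](CCCCC(C)C)c4c(OCc3ccccc3)c5c(c(C(=O)C(C)C)c4OCc3ccccc3)OC(C)(C)CC5)c(OCc3ccccc3)c2c1OC(C)(C)CC2
A2 | alternative 1 | (2R)-1-{2,4-bis(benzyloxy)-3-[(1R)-1-[2,6-bis(benzyloxy)-4-bromo-3-(3-hydroxy-3-methylbutyl)-5-(2-methylpropanoyl)phenyl]-6-methylheptyl]-6-bromo-5-(3-hydroxy-3-methylbutyl)phenyl}-2-methylbutan-1-one | CC[C@@H](C)C(=O)c1c(OCc3ccccc3)c([C@H](CCCCC(C)C)c4c(OCc3ccccc3)c(CCC(C)(C)O)c(Br)c(C(=O)C(C)C)c4OCc3ccccc3)c(OCc3ccccc3)c(CCC(C)(C)O)c1Br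
A3 | alternative 2 | 6-[(1R)-1-[5,7-bis(benzyloxy)-2,2-dimethylchroman-6-yl]-6-methylheptyl]-2,2-dimethyl-5-[(triisopropylsilyl)oxy]chroman-7-ol | Oc1cc2OC(C)(C)CCc2c(O[Si](C(C)C)(C(C)C)C(C)C)c1[C@H](CCCCC(C)C)c6c(OCc3ccccc3)c4c(cc6OCc5ccccc5)OC(C)(C)CC4
A4 | alternative 2 | 3,3-dimethyl-2-oxabicyclo[4.2.0]oct-1(6)-en-7-one | O=C1CC2=C1CCC(C)(C)O2
A5 | alternative 2 | {[(3S)-3-[5,7-bis(benzyloxy)-2,2-dimethylchroman-6-yl]-8-methylnon-1-yn-1-yl]oxy}triisopropylsilane | CC(C)[Si](C(C)C)(C(C)C)OC#C[C@H](CCCCC(C)C)c1c(OCc2ccccc2)c3c(cc1OCc4ccccc4)OC(C)(C)CC3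
A6 | alternative 3 | (2R)-1-{5,7-bis(benzyloxy)-6-[(1R)-1-[5,7-dihydroxy-2,2-dimethyl-8-(2-methylpropanoyl)chroman-6-yl]-6-methylheptyl]-2,2-dimethylchroman-8-yl}-2-methylbutan-1-one | CC[C@@H](C)C(=O)c1c(OCc3ccccc3)c([C@H](CCCCC(C)C)c4c(O)c5c(c(C(=O)C(C)C)c4O)OC(C)(C)CC5)c(OCc3ccccc3)c2c1OC(C)(C)CC2
A7 | alternative 3 | bis(2,4,6-trichlorophenyl) 2-[(1R)-1-{5,7-bis(benzyloxy)-2,2-dimethyl-8-[(2R)-2-methylbutanoyl]chroman-6-yl}-6-methylheptyl]propanedioate | CC[C@@H](C)C(=O)c1c(OCc3ccccc3)c([C@H](CCCCC(C)C)C(C(=O)Oc4c(Cl)cc(Cl)cc4Cl)C(=O)Oc5c(Cl)cc(Cl)cc5Cl)c(OCc3ccccc3)c2c1OC(C)(C)CC2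
A8 | alternative 3 | (1E)-1-(6,6-dimethyloxan-2-ylidene)-3-methylbutan-2-one | CC(C)C(=O)/C=C1\CCCC(C)(C)O1
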